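**Retrosynthetic overview**
1. End game on ring B and O7: MOM hydrolysis and chelation-controlled cleavage of the 7-O-methyl ether next to the C8 formyl group. The C3' prenyl group comes from an aromatic Claisen rearrangement of the 2'-O-(1,1-dimethylallyl) ether, whose only free ortho carbon is C3'.
2. Key disconnection O1–C8a: pyran ring C is closed last by a ring-contracting Smiles-type switch of a 10,11-dihydrodibenzo[b,f]oxepine in which O2' of ring B is parked on C8a. The C2 alkoxide adds to C8a, and O2' leaves as the free 2'-phenol that the Claisen step needs.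
3. Enabling feature: in ring A, C8a is the beta carbon of the vinylogous formate O–C8a=C8–CH=O (ortho to the C8 formyl group). The 2'-oxygen of ring B lies within seven-ring reach of C8a, so one ether oxygen on C8a can be exchanged for another by addition-elimination.
4. Hidden symmetry: C4 and the formyl carbon flank C8a, and O5 and O7 flank C6, so ring A comes from C2v-symmetric 2-fluoro-4,6-dimethoxyisophthalaldehyde. SNAr (O2'–C8a) and then a Perkin closure (C3=C4) build the oxepine, and an iridium-catalysed asymmetric hydrogenation sets C3.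
5. Ring order: rings A and B are bought. A temporary lactone masks O2', a temporary oxepine follows, and pyran ring C forms as the oxepine opens.

Key step: step 9

Remark on locants: explanations use isoflavan locants (O1, C2, C3, C4, C4a, C5 to C8, C8a, primed for ring B). Names of the oxepines use dibenzo[b,f]oxepine locants, in which C10 is the later C3, C11 the later C4 and C4a the later C8a.
Assumption: the enantiomer of the spiro phosphine-oxazoline ligand that delivers the R acid in step 6 is chosen by trial. The carbonate reagent of step 10 is taken as a catalogue compound (otherwise one operation from 2-methylbut-3-en-2-ol and Boc2O).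

**Step 1**
Reactants: 1 2-fluoro-4,6-dimethoxybenzaldehyde
Product: 2 2-fluoro-4,6-dimethoxybenzene-1,3-dicarbaldehyde
Conditions: Cl2CHOMe, TiCl4, CH2Cl2, 0 °C to rt; then ice-water
Reagents that add atoms: dichloromethyl methyl ether, COC(Cl)Cl; water, O
Why: Rieche formylation (electrophilic aromatic substitution) should go to C3, which is ortho and para to the two methoxy groups and flanked only by the small fluorine, and not to C5, which is buttressed between two methoxy groups, so that the C2v-symmetric dialdehyde results.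

**Step 2**
Reactants: 3 2-(2,4-dihydroxyphenyl)acetic acid
Product: 4 6-hydroxy-1-benzofuran-2(3H)-one
Conditions: p-TsOH·H2O (cat.), PhMe, reflux, azeotropic removal of water
Reagents that add atoms: none
Why: Acid-catalysed lactonisation can engage only the ortho hydroxyl group in a five-membered ring and so tells the two phenols of ring B apart without a selective protection.

**Step 3**
Reactants: 4 6-hydroxy-1-benzofuran-2(3H)-one
Product: 5 6-(methoxymethoxy)-1-benzofuran-2(3H)-one
Conditions: MOMCl, iPr2NEt, CH2Cl2, 0 °C to rt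
Reagents that add atoms: chloromethyl methyl ether, COCCl
Why: Base-mediated O-alkylation (MOM ether formation) takes the only free phenol, the later 4'-OH, and the hindered amine does not open the aryl lactone.

**Step 4**
Reactants: 5 6-(methoxymethoxy)-1-benzofuran-2(3H)-one; 2 2-fluoro-4,6-dimethoxybenzene-1,3-dicarbaldehyde
Product: 7 2-[2-(2,6-diformyl-3,5-dimethoxyphenoxy)-4-(methoxymethoxy)phenyl]acetic acid, via dipotassium phenoxide carboxylate 6 (not isolated)
Conditions: KOH (2.0 equiv), DMSO–H2O, rt; then 2, rt to 40 °C; then cold dilute HCl to pH 4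
Reagents that add atoms: potassium hydroxide, [K+].[OH-]
Why: Saponification of the aryl lactone frees the 2'-phenoxide, which displaces the fluoride between two ortho formyl groups in a nucleophilic aromatic substitution (SNAr) that the much less nucleophilic carboxylate cannot rival, and the symmetry of 2 allows one product only.

**Step 5**
Reactants: 7 2-[2-(2,6-diformyl-3,5-dimethoxyphenoxy)-4-(methoxymethoxy)phenyl]acetic acid
Product: 8 4-formyl-1,3-dimethoxy-7-(methoxymethoxy)dibenzo[b,f]oxepine-10-carboxylic acid
Conditions: Ac2O, Et3N, 110 °C; then H2O–THF, rt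
Reagents that add atoms: none
Why: Intramolecular Perkin condensation of the mixed-anhydride enolate with one of the two equivalent formyl groups closes the seven-membered ring, the tether limiting the reaction to one formyl group and fixing the cis-diaryl alkene geometry.

**Step 6**
Reactants: 8 4-formyl-1,3-dimethoxy-7-(methoxymethoxy)dibenzo[b,f]oxepine-10-carboxylic acid
Product: 9 (10R)-4-formyl-1,3-dimethoxy-7-(methoxymethoxy)-10,11-dihydrodibenzo[b,f]oxepine-10-carboxylic acid
Conditions: H2 (10 atm), [Ir(cod)(L)][B(3,5-(CF3)2C6H3)4] (1 mol %, L = spirobiindane phosphine-oxazoline ligand, the diastereomer with opposite CIP descriptors at the spiro axis and the oxazoline stereocenter, as the enantiomer that furnishes 9), Et3N, MeOH, 45 °C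
Reagents that add atoms: none
Why: Carboxylate-directed iridium-catalysed asymmetric hydrogenation of an alpha-aryl cinnamic acid, a substrate class with the same cis-diaryl geometry as 8, lets the chiral pocket of the spiro ligand select the alkene face and set C10 (the later C3) as R, and any concurrent reduction of the formyl group is harmless because step 7 reduces it anyway.

**Step 7**
Reactants: 9 (10R)-4-formyl-1,3-dimethoxy-7-(methoxymethoxy)-10,11-dihydrodibenzo[b,f]oxepine-10-carboxylic acid
Product: 10 [(10R)-4-(hydroxymethyl)-1,3-dimethoxy-7-(methoxymethoxy)-10,11-dihydrodibenzo[b,f]oxepin-10-yl]methanol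
Conditions: LiAlH4, THF, 0 °C to rt; then H2O
Reagents that add atoms: none
Why: Hydride reduction of the carboxylate and the aldehyde by LiAlH4 gives the diol, and C10 is safe because the carboxylate salt does not enolise.

**Step 8**
Reactants: 10 [(10R)-4-(hydroxymethyl)-1,3-dimethoxy-7-(methoxymethoxy)-10,11-dihydrodibenzo[b,f]oxepin-10-yl]methanol
Product: 11 (10R)-10-(hydroxymethyl)-1,3-dimethoxy-7-(methoxymethoxy)-10,11-dihydrodibenzo[b,f]oxepine-4-carbaldehyde
Conditions: MnO2 (activated, excess), CH2Cl2, rt
Reagents that add atoms: none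
Why: Chemoselective MnO2 oxidation takes the electron-rich benzylic alcohol to the aldehyde and leaves the saturated primary alcohol untouched, which re-arms ring A for the next step.

**Step 9**
Reactants: 11 (10R)-10-(hydroxymethyl)-1,3-dimethoxy-7-(methoxymethoxy)-10,11-dihydrodibenzo[b,f]oxepine-4-carbaldehyde
Product: 13 (3R)-3-[2-hydroxy-4-(methoxymethoxy)phenyl]-5,7-dimethoxychromane-8-carbaldehyde, via bridged Meisenheimer adduct 12 (not isolated)
Conditions: NaH (1.2 equiv), THF, 0 °C to 65 °C; then AcOH
Reagents that add atoms: none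
Why: Proposed new method: the sodium alkoxide at C2 adds to C8a of ring A, the carbon that bears the 2'-aryloxy group and stands ortho to the C8 formyl group, to give the bridged Meisenheimer adduct 12 with its charge on the formyl oxygen, and 12 then expels the ring B phenoxide, so that an addition-elimination exchanges the seven-membered oxepine for the six-membered pyran ring C. The closest known reaction types are the oxygen-to-oxygen Smiles rearrangement of activated diaryl ethers and the alkoxide ring closure of 3-(2-fluoro-3-formylaryl)propan-1-ols to chromans, and the new element is a nucleofuge that is itself a ring member, which turns the event into a ring-contracting skeletal switch. Ring C closes in the 6-exo-trig mode onto the C8a=C8 bond of the vinylogous formate O-C8a=C8-CH=O, and the bicyclo[3.2.2]nonane core of 12 is reached with little strain from the oxepine conformer that carries the CH2O arm pseudo-axial. No stereocenter is formed in 13, since C3 has no acidic hydrogen and keeps its R configuration, and the transient center C8a of 12 is dictated by the bridge from C3. The selectivity needed is C8a against C5, whose methoxy group is para to the formyl group and would also give a six-membered ring, and it is secured by the intact oxepine, which holds C3 on the C8a side of the C4a-C4 axis and keeps the oxygen out of reach of C5, by sodium chelation to the formyl oxygen in THF, and by the better nucleofuge at C8a. The change from an alkoxide to a phenoxide and the loss of seven-ring strain make the switch irreversible.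

**Step 10**
Reactants: 13 (3R)-3-[2-hydroxy-4-(methoxymethoxy)phenyl]-5,7-dimethoxychromane-8-carbaldehyde
Product: 14 (3R)-5,7-dimethoxy-3-[4-(methoxymethoxy)-2-(2-methylbut-3-en-2-yloxy)phenyl]chromane-8-carbaldehyde
Conditions: Pd(PPh3)4 (5 mol %), tert-butyl (2-methylbut-3-en-2-yl) carbonate, THF, 0 °C to rt
Reagents that add atoms: tert-butyl (2-methylbut-3-en-2-yl) carbonate, CC(C)(C)OC(=O)OC(C)(C)C=C
Why: In this Tsuji-Trost type O-allylation zerovalent palladium ionises the tertiary carbonate, the tert-butoxide set free deprotonates the only phenol, and kinetic attack at the more substituted allyl terminus gives the 1,1-dimethylallyl ether.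

**Step 11**
Reactants: 14 (3R)-5,7-dimethoxy-3-[4-(methoxymethoxy)-2-(2-methylbut-3-en-2-yloxy)phenyl]chromane-8-carbaldehyde
Product: 16 (3R)-3-[2-hydroxy-4-(methoxymethoxy)-3-(3-methylbut-2-enyl)phenyl]-5,7-dimethoxychromane-8-carbaldehyde, via ortho-dienone 15 (not isolated)
Conditions: PhMe, 110 °C, sealed tube
Reagents that add atoms: none
Why: The aromatic Claisen rearrangement, a [3,3]-sigmatropic shift with allyl inversion, can reach only C3' because the other ortho carbon C1' is substituted, and enolisation of dienone 15 gives the 3'-prenyl phenol without touching C3.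

**Step 12**
Reactants: 16 (3R)-3-[2-hydroxy-4-(methoxymethoxy)-3-(3-methylbut-2-enyl)phenyl]-5,7-dimethoxychromane-8-carbaldehyde
Product: 17 (3R)-7-hydroxy-3-[2-hydroxy-4-(methoxymethoxy)-3-(3-methylbut-2-enyl)phenyl]-5-methoxychromane-8-carbaldehyde
Conditions: MgI2 (2 equiv), Et2O–PhMe, 60 °C; then H2O
Reagents that add atoms: none
Why: In this chelation-controlled aryl methyl ether cleavage magnesium held between the formyl oxygen and O7 activates that methyl group for SN2 attack by iodide, the 5-methoxy group has no neighbouring carbonyl, the O1–C2 bond is a beta-branched primary center far slower than methyl, and the neutral medium spares the prenyl and MOM groups.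

**Step 13**
Reactants: 17 (3R)-7-hydroxy-3-[2-hydroxy-4-(methoxymethoxy)-3-(3-methylbut-2-enyl)phenyl]-5-methoxychromane-8-carbaldehyde
Product: 18 (3R)-3-[2,4-dihydroxy-3-(3-methylbut-2-enyl)phenyl]-7-hydroxy-5-methoxychromane-8-carbaldehyde (target)
Conditions: aq HCl (3 M), THF–iPrOH, 45 °C
Reagents that add atoms: none
Why: Mild acid hydrolysis of the MOM acetal, standard for ortho-prenyl phenols, frees the 4'-OH under conditions too weak to cyclise the prenyl group onto a neighbouring phenol or to disturb C3.

**Compound list**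
1 | 2-fluoro-4,6-dimethoxybenzaldehyde | COc1cc(F)c(C=O)c(OC)c1 | starting material
2 | 2-fluoro-4,6-dimethoxybenzene-1,3-dicarbaldehyde | COc1cc(OC)c(C=O)c(F)c1C=O | intermediate
3 | 2-(2,4-dihydroxyphenyl)acetic acid | OC(=O)Cc1ccc(O)cc1O | starting material
4 | 6-hydroxy-1-benzofuran-2(3H)-one | O=C1Cc2ccc(O)cc2O1 | intermediate
5 | 6-(methoxymethoxy)-1-benzofuran-2(3H)-one | COCOc1ccc2CC(=O)Oc2c1 | intermediate
6 | dipotassium 2-[4-(methoxymethoxy)-2-oxidophenyl]acetate | COCOc1ccc(CC(=O)[O-])c([O-])c1.[K+].[K+] | intermediate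
7 | 2-[2-(2,6-diformyl-3,5-dimethoxyphenoxy)-4-(methoxymethoxy)phenyl]acetic acid | COCOc1ccc(CC(=O)O)c(Oc2c(C=O)c(OC)cc(OC)c2C=O)c1 | intermediate
8 | 4-formyl-1,3-dimethoxy-7-(methoxymethoxy)dibenzo[b,f]oxepine-10-carboxylic acid | OC(=O)C1=Cc2c(OC)cc(OC)c(C=O)c2Oc2cc(OCOC)ccc12 | intermediate
9 | (10R)-4-formyl-1,3-dimethoxy-7-(methoxymethoxy)-10,11-dihydrodibenzo[b,f]oxepine-10-carboxylic acid | OC(=O)[C@@H]1Cc2c(OC)cc(OC)c(C=O)c2Oc2cc(OCOC)ccc12 | intermediate
10 | [(10R)-4-(hydroxymethyl)-1,3-dimethoxy-7-(methoxymethoxy)-10,11-dihydrodibenzo[b,f]oxepin-10-yl]methanol | OC[C@@H]1Cc2c(OC)cc(OC)c(CO)c2Oc2cc(OCOC)ccc12 | intermediate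
11 | (10R)-10-(hydroxymethyl)-1,3-dimethoxy-7-(methoxymethoxy)-10,11-dihydrodibenzo[b,f]oxepine-4-carbaldehyde | OC[C@@H]1Cc2c(OC)cc(OC)c(C=O)c2Oc2cc(OCOC)ccc12 | intermediate
12 | sodium salt of the bridged Meisenheimer adduct (O1 and O2' both on sp3 C8a, charge on the formyl oxygen, C3 R) | [Na+].[O-]C=C1C(OC)=CC(OC)=C2C[C@H]3CO[C@@]12Oc1cc(OCOC)ccc13 | intermediate
13 | (3R)-3-[2-hydroxy-4-(methoxymethoxy)phenyl]-5,7-dimethoxychromane-8-carbaldehyde | COc1cc(OC)c(C=O)c2c1C[C@H](c1ccc(OCOC)cc1O)CO2 | intermediate
14 | (3R)-5,7-dimethoxy-3-[4-(methoxymethoxy)-2-(2-methylbut-3-en-2-yloxy)phenyl]chromane-8-carbaldehyde | COc1cc(OC)c(C=O)c2c1C[C@H](c1ccc(OCOC)cc1OC(C)(C)C=C)CO2 | intermediate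
15 | ortho-dienone of the Claisen step (6-prenylcyclohexa-2,4-dienone, either epimer at the prenyl-bearing carbon, C3 R) | COc1cc(OC)c(C=O)c2c1C[C@H](C1=CC=C(OCOC)C(CC=C(C)C)C1=O)CO2 | intermediate
16 | (3R)-3-[2-hydroxy-4-(methoxymethoxy)-3-(3-methylbut-2-enyl)phenyl]-5,7-dimethoxychromane-8-carbaldehyde | COc1cc(OC)c(C=O)c2c1C[C@H](c1ccc(OCOC)c(CC=C(C)C)c1O)CO2 | intermediate
17 | (3R)-7-hydroxy-3-[2-hydroxy-4-(methoxymethoxy)-3-(3-methylbut-2-enyl)phenyl]-5-methoxychromane-8-carbaldehyde | COc1cc(O)c(C=O)c2c1C[C@H](c1ccc(OCOC)c(CC=C(C)C)c1O)CO2 | intermediate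
18 | (3R)-3-[2,4-dihydroxy-3-(3-methylbut-2-enyl)phenyl]-7-hydroxy-5-methoxychromane-8-carbaldehyde | COc1cc(O)c(C=O)c2c1C[C@H](c1ccc(O)c(CC=C(C)C)c1O)CO2 | target

**Step count**
- Total step count: 13.
- Longest linear sequence: 12 steps (from 3, steps 2 to 13).

**Steps most likely to fail**

Step 9. Ring A is activated by one formyl group only and carries two donor methoxy groups. Addition of the alkoxide may therefore be too slow, and hydride transfer between alkoxide and aldehyde of two molecules may take over. The fallback gives up the temporary ring and uses fluoride as the nucleofuge, which is known chemistry. It sets out from 6 and 2 and comes back at 13.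
- Salt 6 is benzylated on the phenoxide oxygen (BnBr, 1 equiv, DMSO; then dilute HCl) to 2-[2-(benzyloxy)-4-(methoxymethoxy)phenyl]acetic acid F1.
- Perkin condensation of F1 with an excess of 2 (Ac2O, Et3N, 100 °C) gives (E)-2-[2-(benzyloxy)-4-(methoxymethoxy)phenyl]-3-(2-fluoro-3-formyl-4,6-dimethoxyphenyl)prop-2-enoic acid F2.
- The hydrogenation conditions of step 6, with the appropriate enantiomer of the ligand, give (2R)-2-[2-(benzyloxy)-4-(methoxymethoxy)phenyl]-3-(2-fluoro-3-formyl-4,6-dimethoxyphenyl)propanoic acid F3.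
- LiAlH4 gives (2R)-2-[2-(benzyloxy)-4-(methoxymethoxy)phenyl]-3-[2-fluoro-3-(hydroxymethyl)-4,6-dimethoxyphenyl]propan-1-ol F4.
- MnO2 gives 3-[(2R)-2-[2-(benzyloxy)-4-(methoxymethoxy)phenyl]-3-hydroxypropyl]-2-fluoro-4,6-dimethoxybenzaldehyde F5.
- NaH in THF closes the same O1–C8a bond by SNAr on the ortho-fluorobenzaldehyde to (3R)-3-[2-(benzyloxy)-4-(methoxymethoxy)phenyl]-5,7-dimethoxychromane-8-carbaldehyde F6.
- Hydrogenolysis (H2, Pd/C, EtOAc) frees the 2'-OH and gives 13.

Step 6. The tub-shaped tricyclic acid may show poor facial selectivity or slow hydrogen uptake. The fallback replaces catalyst control by auxiliary-controlled protonation of a ketene. It sets out from 8 and comes back at 10.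
- Acid 8 is hydrogenated without control ([Ir(cod)(PCy3)(py)]PF6, H2, CH2Cl2) to racemic 4-formyl-1,3-dimethoxy-7-(methoxymethoxy)-10,11-dihydrodibenzo[b,f]oxepine-10-carboxylic acid F7.
- 1-Chloro-N,N,2-trimethylprop-1-en-1-amine converts F7 under neutral conditions into the racemic acid chloride F8.
- Et3N in PhMe gives the aryl alkyl ketene F9.
- (R)-Pantolactone adds at −78 °C with diastereoselective protonation at C10, so that both enantiomers of F7 converge on (3R)-4,4-dimethyl-2-oxooxolan-3-yl (10R)-4-formyl-1,3-dimethoxy-7-(methoxymethoxy)-10,11-dihydrodibenzo[b,f]oxepine-10-carboxylate F10.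
- LiAlH4 reduces ester, lactone and aldehyde together and delivers diol 10.

Step 10. The hindered phenoxide may attack the unsubstituted allyl terminus, or the branched ether may isomerise to the linear one on palladium. Either event would lead the Claisen step to the wrong allyl connectivity. The fallback uses a copper-catalysed propargylic substitution, which can give the tertiary ether only. It sets out from 13 and comes back at 14.
- Phenol 13 is alkylated with 3-chloro-3-methylbut-1-yne (CuCl2 cat., DBU, MeCN, 0 °C) to (3R)-5,7-dimethoxy-3-[4-(methoxymethoxy)-2-(2-methylbut-3-yn-2-yloxy)phenyl]chromane-8-carbaldehyde F11.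
- Semi-hydrogenation (H2, Pd/CaCO3 poisoned by Pb(OAc)2, quinoline, EtOAc) gives 14.

**Further compounds**
F1 | step 9 | 2-[2-(benzyloxy)-4-(methoxymethoxy)phenyl]acetic acid | COCOc1ccc(CC(=O)O)c(OCc2ccccc2)c1
F2 | step 9 | (E)-2-[2-(benzyloxy)-4-(methoxymethoxy)phenyl]-3-(2-fluoro-3-formyl-4,6-dimethoxyphenyl)prop-2-enoic acid | OC(=O)/C(c1ccc(OCOC)cc1OCc1ccccc1)=C/c1c(F)c(C=O)c(OC)cc1OC
F3 | step 9 | (2R)-2-[2-(benzyloxy)-4-(methoxymethoxy)phenyl]-3-(2-fluoro-3-formyl-4,6-dimethoxyphenyl)propanoic acid | OC(=O)[C@H](Cc1c(F)c(C=O)c(OC)cc1OC)c1ccc(OCOC)cc1OCc1ccccc1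
F4 | step 9 | (2R)-2-[2-(benzyloxy)-4-(methoxymethoxy)phenyl]-3-[2-fluoro-3-(hydroxymethyl)-4,6-dimethoxyphenyl]propan-1-ol | OC[C@H](Cc1c(F)c(CO)c(OC)cc1OC)c1ccc(OCOC)cc1OCc1ccccc1
F5 | step 9 | 3-[(2R)-2-[2-(benzyloxy)-4-(methoxymethoxy)phenyl]-3-hydroxypropyl]-2-fluoro-4,6-dimethoxybenzaldehyde | OC[C@H](Cc1c(F)c(C=O)c(OC)cc1OC)c1ccc(OCOC)cc1OCc1ccccc1
F6 | step 9 | (3R)-3-[2-(benzyloxy)-4-(methoxymethoxy)phenyl]-5,7-dimethoxychromane-8-carbaldehyde | COc1cc(OC)c(C=O)c2c1C[C@H](c1ccc(OCOC)cc1OCc1ccccc1)CO2
F7 | step 6 | racemic 4-formyl-1,3-dimethoxy-7-(methoxymethoxy)-10,11-dihydrodibenzo[b,f]oxepine-10-carboxylic acid | OC(=O)C1Cc2c(OC)cc(OC)c(C=O)c2Oc2cc(OCOC)ccc12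
F8 | step 6 | racemic 4-formyl-1,3-dimethoxy-7-(methoxymethoxy)-10,11-dihydrodibenzo[b,f]oxepine-10-carbonyl chloride | ClC(=O)C1Cc2c(OC)cc(OC)c(C=O)c2Oc2cc(OCOC)ccc12
F9 | step 6 | 1,3-dimethoxy-7-(methoxymethoxy)-10-(oxomethylidene)-10,11-dihydrodibenzo[b,f]oxepine-4-carbaldehyde (ketene) | O=C=C1Cc2c(OC)cc(OC)c(C=O)c2Oc2cc(OCOC)ccc12
F10 | step 6 | (3R)-4,4-dimethyl-2-oxooxolan-3-yl (10R)-4-formyl-1,3-dimethoxy-7-(methoxymethoxy)-10,11-dihydrodibenzo[b,f]oxepine-10-carboxylate | CC1(C)COC(=O)[C@@H]1OC(=O)[C@@H]1Cc2c(OC)cc(OC)c(C=O)c2Oc2cc(OCOC)ccc12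
F11 | step 10 | (3R)-5,7-dimethoxy-3-[4-(methoxymethoxy)-2-(2-methylbut-3-yn-2-yloxy)phenyl]chromane-8-carbaldehyde | COc1cc(OC)c(C=O)c2c1C[C@H](c1ccc(OCOC)cc1OC(C)(C)C#C)CO2
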